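**Retrosynthetic overview**
- The C4 carbinol comes from a site- and cis-selective 1,2-reduction of the (2S)-chromene-4,5-dione.
- The pyran ring of that dione is opened at O1–C2: an enantioselective 6-endo oxa-Michael ring closure of an open 2-[(E)-icos-2-enoyl]cyclohexane-1,3-dione forms this C–O bond and sets C2 (key step).
- The enoyl triketone comes from aldol condensation of 2-acetylcyclohexane-1,3-dione with octadecanal.
- Ring order: the carbocycle is bought; the pyran ring is closed second, by the C–O bond.

Assumption: both starting materials are bought (octadecanal freshly distilled); the sense of induction in step 2 cannot be predicted, so the route is written with the (R)-acid and the (S)-acid is used instead if the (R)-acid gives the (2R)-product.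

**Step 1**
Reactants: 1 2-acetylcyclohexane-1,3-dione; 2 octadecanal
Product: 4 3-hydroxy-2-[(2E)-icos-2-enoyl]cyclohex-2-en-1-one, via aldol adduct 3 (not isolated)
Conditions: pyrrolidine (0.3 equiv), 4 Å MS, CH2Cl2, 0 °C to rt, 2 added over 4 h; cold 0.5 M HCl wash
Reagents that add atoms: none
Why: Claisen–Schmidt-type aldol condensation under enamine catalysis (the amine protocol used for 2-cinnamoyl-1,3-diones and in the Kabbe chromanone synthesis): the acetyl group adds to the aldehyde, aldol adduct 3 loses water in the flask to the conjugated E-enone, which is kept as its chelated enol; slow addition of 2 limits aldehyde self-condensation and no stereocentre survives.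

**Step 2**
Reactants: 4 3-hydroxy-2-[(2E)-icos-2-enoyl]cyclohex-2-en-1-one
Product: 6 (2S)-2-heptadecyl-2,3,7,8-tetrahydro-4H-chromene-4,5(6H)-dione, via pyranol enol 5 (not isolated)
Conditions: (R)-3,3'-bis(2,4,6-triisopropylphenyl)-1,1'-binaphthyl-2,2'-diyl hydrogen phosphate (5 mol %), 5 Å MS, toluene, −30 °C, 48 h
Reagents that add atoms: none
Why: Proposed new method: chiral phosphoric acid-catalysed enantioselective 6-endo-trig oxa-Michael cycloisomerisation of an enolised 2-enoyl-1,3-dione (equivalently an oxa-6π closure of its cross-conjugated dienol tautomer), in which the catalyst P=O accepts the hydrogen bond of the enol O–H while P–OH activates the enoyl C=O, the ring enol oxygen forms the O1–C2 bond inside the chiral pocket to give enol 5, and the same acid relays the proton to C3 so that 5 ketonises irreversibly to 6 (if closure to 5 is reversible, C2 is instead fixed by catalyst-selective ketonisation of one enantiomer of 5, which still funnels to one enantiomer of 6); the base-free, cold medium avoids the E1cB ring opening that would racemise C2; closest known reaction type: phosphoric acid-catalysed asymmetric intramolecular oxa-Michael additions of alcohols and phenols to enones and enoyl thioesters, not yet shown for a vinylogous-acid O–H nucleophile or a triketone substrate.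

**Step 3**
Reactants: 6 (2S)-2-heptadecyl-2,3,7,8-tetrahydro-4H-chromene-4,5(6H)-dione
Product: 7 (2S,4R)-2-heptadecyl-4-hydroxy-2,3,4,6,7,8-hexahydro-5H-chromen-5-one
Conditions: NaBH4 (0.6 equiv), CeCl3·7H2O (1.1 equiv), MeOH/CH2Cl2 3:1, −78 °C, 1 h; pH 7 phosphate buffer
Reagents that add atoms: none
Why: Luche 1,2-reduction: C4=O is the carbonyl of the dihydropyran-4-one half (the less stabilised vinylogous ester, inductively activated by O1 through C2–C3, the type that NaBH4/CeCl3 reduces at −78 °C), whereas C5=O is a 3-alkoxycyclohexenone carbonyl that normally needs a higher temperature or a stronger hydride, and product 7 is itself such a deactivated enone so it is not reduced further; hydride adds axially to the half-chair that carries the C2 chain pseudo-equatorial, giving the pseudo-equatorial 4-OH cis to the chain, which is 4R for 2S.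

**Compound list**
1 | 2-acetylcyclohexane-1,3-dione (drawn as enol) | CC(=O)C1=C(O)CCCC1=O | starting material
2 | octadecanal | CCCCCCCCCCCCCCCCCC=O | starting material
3 | 3-hydroxy-2-(3-hydroxyicosanoyl)cyclohex-2-en-1-one, racemic aldol adduct, not isolated | CCCCCCCCCCCCCCCCCC(O)CC(=O)C1=C(O)CCCC1=O | intermediate
4 | 3-hydroxy-2-[(2E)-icos-2-enoyl]cyclohex-2-en-1-one | CCCCCCCCCCCCCCCCC/C=C/C(=O)C1=C(O)CCCC1=O | intermediate
5 | (2S)-2-heptadecyl-4-hydroxy-7,8-dihydro-2H-chromen-5(6H)-one, enol, not isolated | CCCCCCCCCCCCCCCCC[C@H]1C=C(O)C2=C(CCCC2=O)O1 | intermediate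
6 | (2S)-2-heptadecyl-2,3,7,8-tetrahydro-4H-chromene-4,5(6H)-dione | CCCCCCCCCCCCCCCCC[C@H]1CC(=O)C2=C(CCCC2=O)O1 | intermediate
7 | (2S,4R)-2-heptadecyl-4-hydroxy-2,3,4,6,7,8-hexahydro-5H-chromen-5-one (2-heptadecyl and 4-OH cis) | CCCCCCCCCCCCCCCCC[C@H]1C[C@@H](O)C2=C(CCCC2=O)O1 | target

**Total step count:** 3. **Longest linear sequence:** 3.

**The three steps most likely to fail**

**Step 2 (the new reaction).** Risks:
- a racemic background cyclisation catalysed by the substrate's own acidic enol;
- too little acidity of the catalyst (the N-triflyl phosphoramide analogue is the first variation to try);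
- unknown sense of induction;
- loss of ee by ring opening.

Fallback (known chemistry, resolution instead of asymmetric catalysis), from 4 back to 6:
- 4 is cyclised without stereocontrol (TsOH·H2O 10 mol %, toluene, 40 °C, the known acid-catalysed closure of 2-enoyl-1,3-diones). This passes through enol 5 and its mirror image, the (2R)-enol F1, and gives 6 together with the (2R)-dione F2 as a racemate.
- Preparative chiral SFC (amylose tris(3,5-dimethylphenylcarbamate) phase, CO2/MeOH) delivers 6.
- F2 can be returned to 4 by DBU (E1cB ring opening) and cold citric acid, and cycled again.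

**Step 3.** Risk: hydride attack at C5 or at both carbonyls; the site preference rests on reactivity analogies, not on a direct precedent for this dione. HMBC and the H4 coupling pattern are the check.

Fallback (site control by intramolecular hydride delivery; C2 set by known asymmetric borylation), from 4 back to 7, bypassing steps 2 and 3:
- Me2SO4, K2CO3, acetone gives the ring methyl enol ether F3.
- Conjugate borylation (CuCl, NaOtBu, (R)-1-[(S)-2-(diphenylphosphino)ferrocenyl]ethyldicyclohexylphosphine or its mirror image, whichever gives the 3S product, bis(pinacolato)diboron, MeOH, THF) gives the (3S)-β-boryl ketone F4.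
- NaBO3·4H2O in THF/H2O oxidises F4 with retention to the (3S)-β-hydroxy ketone F5.
- Evans–Tishchenko reduction (SmI2 30 mol %, PhCHO, THF, −10 °C) transfers hydride from the hemiacetal on the C3 oxygen to the acyl carbonyl only. It gives the 1,3-anti diol monobenzoate F6 with the new carbinol R.
- K2CO3 in MeOH removes the benzoate; the freed alkoxide displaces methoxide at the vinylogous ester carbon (C–O ring closure with retention at both centres) and gives 7.

**Step 1.** Risks: self-aldol of octadecanal, and premature racemic ring closure of 4 on work-up or silica, which would spoil step 2.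

Fallback (olefination instead of aldol condensation), from 2 back to 4:
- Purchased cyclohexane-1,3-dione (O=C1CCCC(=O)C1) is acylated with diethylphosphonoacetic acid (DCC, DMAP, CH2Cl2) to the enol ester F7.
- DMAP rearranges F7 in the same flask to the C-acyl triketone phosphonate F8.
- F8 is deprotonated twice (KOtBu 2.1 equiv, THF, 0 °C) and condensed with 2 in a Horner–Wadsworth–Emmons olefination. The E-enone forms as its potassium triketonate, which cannot cyclise, and cold citric acid releases 4.

**Further compounds**
F1 | step 2 | (2R)-2-heptadecyl-4-hydroxy-7,8-dihydro-2H-chromen-5(6H)-one, enol, not isolated | CCCCCCCCCCCCCCCCC[C@@H]1C=C(O)C2=C(CCCC2=O)O1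
F2 | step 2 | (2R)-2-heptadecyl-2,3,7,8-tetrahydro-4H-chromene-4,5(6H)-dione | CCCCCCCCCCCCCCCCC[C@@H]1CC(=O)C2=C(CCCC2=O)O1
F3 | step 3 | 2-[(2E)-icos-2-enoyl]-3-methoxycyclohex-2-en-1-one | CCCCCCCCCCCCCCCCC/C=C/C(=O)C1=C(OC)CCCC1=O
F4 | step 3 | 3-methoxy-2-[(3S)-3-(4,4,5,5-tetramethyl-1,3,2-dioxaborolan-2-yl)icosanoyl]cyclohex-2-en-1-one | CCCCCCCCCCCCCCCCC[C@H](B1OC(C)(C)C(C)(C)O1)CC(=O)C1=C(OC)CCCC1=O
F5 | step 3 | 2-[(3S)-3-hydroxyicosanoyl]-3-methoxycyclohex-2-en-1-one | CCCCCCCCCCCCCCCCC[C@H](O)CC(=O)C1=C(OC)CCCC1=O
F6 | step 3 | (1R,3S)-1-hydroxy-1-(2-methoxy-6-oxocyclohex-1-en-1-yl)icosan-3-yl benzoate | CCCCCCCCCCCCCCCCC[C@H](OC(=O)c1ccccc1)C[C@@H](O)C1=C(OC)CCCC1=O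
F7 | step 1 | 3-oxocyclohex-1-en-1-yl 2-(diethoxyphosphoryl)acetate, not isolated | CCOP(=O)(OCC)CC(=O)OC1=CC(=O)CCC1
F8 | step 1 | diethyl [2-(2-hydroxy-6-oxocyclohex-1-en-1-yl)-2-oxoethyl]phosphonate | CCOP(=O)(OCC)CC(=O)C1=C(O)CCCC1=O
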